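A direct plan would build ring B first: the enone A1 (cut down from (R)-pulegone) would be alkylated twice at C9, first with the side-chain iodide A2 and then with a butynyl bromide.
Ring C would then be closed by a gold-catalysed addition of a ring B enol silane to the alkyne, and ring A last, by 6-endo cyclisation of the acyl radical from selenoester A3 onto a C10 methylene group.
Its weakest step would be this last closure of C1–C2: a secondary acyl radical that must reach an alkene lodged between two quaternary carbons competes with loss of CO and with direct reduction, and it would be run on the most advanced material.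
The second weak point would be the base equilibration next to a C3 ketone (and later of a C3 aldehyde) that is asked to set C4 and C3: both centres would rest on small energy differences in a bridged ring that are hard to foresee.
The third would be step economy: about nine functional-group steps between the bicyclic ketone and A3 bring in only C1 and C2, and about seven steps go into A2 for one stereocentre that (S)-linalool already carries.

Plan of the new route
Retrosynthesis: after removal of the acetate and two silyl groups, the bicyclo[2.2.2]octanone is cut at C3–C4 and C5–C10 (retro-Diels–Alder), which opens rings B and C at once and leaves ring A as a 4,4-disubstituted cyclohexenone.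
The feature that allows this: the C2 ketone lies in the two-carbon bridge C1–C2 next to bridgehead C3, so the cage is the adduct of the ring A 2-silyloxydiene C10=C1–C2(OSi)=C3; the C6 oxygen lies next to C5, so as a ketone it activates the C4=C5 dienophile inside the three-atom tether C6–C7–C8 that becomes ring B.
The precursor is cut further at C8–C9 (Ireland–Claisen rearrangement of a cyclohexenyl propanoate, one catalyst-made carbinol centre relayed to C9 and C8) and at C9–C11 (Negishi coupling of 3-bromocyclohexenone with an iodide degraded from (S)-linalool, which brings C13).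
Ring order: ring A is bought, rings B and C arise together in the key step, which sets C3, C4, C5 and C10 in one event from C9 and the alkene geometry; C6 follows by reduction.
The weak steps above do not occur: there is no radical ring closure, no centre is left to an epimerisation, C1 and C2 are ring atoms from the start, and the side-chain stereocentre is bought.

Key step: step 14

Assumption: (S)-(+)-linalool of high enantiomeric purity is taken as commercially available.
Atom numbers used throughout: ring A = C1–C2–C3–C4–C5–C10; ring B = C5–C6–C7–C8–C9–C10; ring C = C3–C4–C5–C10–C9–C20 (C20 is the CH2 between C9 and C3); Me17 on C8, Me18 on C4, Me19 on C5; side chain C11–C12–C13(Me16)(O)–C14=C15 on C9. TBS = tert-butyldimethylsilyl.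

Step 1
Reactants: 1 (S)-(+)-linalool
Product: 2 tert-butyl{[(3S)-3,7-dimethylocta-1,6-dien-3-yl]oxy}dimethylsilane
Conditions: TBSOTf, 2,6-lutidine, CH2Cl2, −78 → 0 °C
Reagents that add atoms: tert-butyldimethylsilyl trifluoromethanesulfonate, CC(C)(C)[Si](C)(C)OS(=O)(=O)C(F)(F)F
Why: Silyl ether protection with a silyl triflate and a hindered base covers the tertiary allylic alcohol, whose S configuration (C13) is bought with the starting material, for all organometallic and oxidation steps.

Step 2
Reactants: 2 tert-butyl{[(3S)-3,7-dimethylocta-1,6-dien-3-yl]oxy}dimethylsilane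
Product: 4 (4S)-4-(tert-butyldimethylsilyloxy)-4-methylhex-5-enal, via ozonide 3 (not isolated)
Conditions: O3, CH2Cl2, −78 °C (Sudan Red 7B as indicator); then PPh3, −78 → 23 °C
Reagents that add atoms: ozone, [O-][O+]=O
Why: Ozonolysis with reductive work-up is selective for the electron-rich trisubstituted alkene, since the vinyl group is monosubstituted and shielded by the neighbouring quaternary silyloxy carbon, and the dye marks the end point.

Step 3
Reactants: 4 (4S)-4-(tert-butyldimethylsilyloxy)-4-methylhex-5-enal
Product: 5 (4S)-4-(tert-butyldimethylsilyloxy)-4-methylhex-5-enoic acid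
Conditions: NaClO2, NaH2PO4, 2-methylbut-2-ene, t-BuOH–H2O, 0 → 23 °C
Reagents that add atoms: sodium chlorite, [Na+].[O-]Cl=O
Why: Pinnick oxidation converts the aldehyde into the acid under buffered conditions, and the alkene scavenger keeps hypochlorous acid away from the vinyl group.

Step 4
Reactants: 5 (4S)-4-(tert-butyldimethylsilyloxy)-4-methylhex-5-enoic acid
Product: 7 (3S)-3-(tert-butyldimethylsilyloxy)-5-iodo-3-methylpent-1-ene, via Barton ester 6 (not isolated)
Conditions: 1-hydroxypyridine-2(1H)-thione, DCC, DMAP (cat.), CH2Cl2, 0 °C, dark; then CHI3, PhH, hν (tungsten lamp), 60 °C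
Reagents that add atoms: iodoform, IC(I)I
Why: Barton decarboxylation in the presence of iodoform (iododecarboxylation) removes the carboxyl carbon as CO2 and leaves iodine on C11, the primary radical having no favourable ring closure onto the vinyl group.

Step 5
Reactants: 7 (3S)-3-(tert-butyldimethylsilyloxy)-5-iodo-3-methylpent-1-ene; 8 3-bromocyclohex-2-en-1-one
Product: 10 3-[(3S)-3-(tert-butyldimethylsilyloxy)-3-methylpent-4-enyl]cyclohex-2-en-1-one, via alkylzinc iodide 9 (not isolated)
Conditions: Zn dust (activated), LiCl, THF, 40 °C; then 8, Pd(PPh3)4 (5 mol %), THF, 50 °C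
Reagents that add atoms: none
Why: Zinc insertion into the primary iodide and Negishi coupling with the vinylic bromide under zerovalent palladium join C11 to C9 and give the 3-alkylcyclohexenone with the ring carbonyl on the later C1, without an alkyllithium that could suffer silyl migration.

Step 6
Reactants: 10 3-[(3S)-3-(tert-butyldimethylsilyloxy)-3-methylpent-4-enyl]cyclohex-2-en-1-one
Product: 11 (1S)-3-[(3S)-3-(tert-butyldimethylsilyloxy)-3-methylpent-4-enyl]cyclohex-2-en-1-ol
Conditions: (R)-2-methyl-CBS-oxazaborolidine (20 mol %), catecholborane, toluene, −78 °C; aq. NaOH work-up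
Reagents that add atoms: none
Why: Corey–Bakshi–Shibata reduction, in which the oxazaborolidine binds the enone with its alkenyl arm as the large group and delivers hydride to one carbonyl face, should give the (1S) allylic alcohol, the only stereocentre of the route that is made by a catalyst, and catecholborane at low temperature leaves the vinyl group alone.

Step 7
Reactants: 11 (1S)-3-[(3S)-3-(tert-butyldimethylsilyloxy)-3-methylpent-4-enyl]cyclohex-2-en-1-ol
Product: 12 (1S)-3-[(3S)-3-(tert-butyldimethylsilyloxy)-3-methylpent-4-enyl]cyclohex-2-en-1-yl propanoate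
Conditions: (EtCO)2O, Et3N, DMAP (cat.), CH2Cl2, 0 → 23 °C
Reagents that add atoms: propanoic anhydride, CCC(=O)OC(=O)CC
Why: DMAP-catalysed acylation of the secondary allylic alcohol installs the propanoate that carries C6, C8 and Me17.

Step 8
Reactants: 12 (1S)-3-[(3S)-3-(tert-butyldimethylsilyloxy)-3-methylpent-4-enyl]cyclohex-2-en-1-yl propanoate
Product: 15 (2S)-2-{(1S)-1-[(3S)-3-(tert-butyldimethylsilyloxy)-3-methylpent-4-enyl]cyclohex-2-en-1-yl}propanoic acid, via silyl ketene acetal 13 (not isolated), via trimethylsilyl ester 14 (not isolated)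
Conditions: LiN(i-Pr)2, TMSCl, Et3N, THF, −78 °C; then 23 → 60 °C; aq. citric acid
Reagents that add atoms: none
Why: Ireland–Claisen rearrangement: kinetic deprotonation in THF gives the (E)-silyl ketene acetal, which in a cyclohexenyl ester should prefer the chair transition state because the boat would press its methyl group onto ring carbon C20, so the C8–C9 bond forms on the ring face that the C1–O bond leaves (chirality transfer sets quaternary C9) and Me17 ends up anti to C20 (sets C8).

Step 9
Reactants: 15 (2S)-2-{(1S)-1-[(3S)-3-(tert-butyldimethylsilyloxy)-3-methylpent-4-enyl]cyclohex-2-en-1-yl}propanoic acid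
Product: 17 (3S)-1-diazo-3-{(1S)-1-[(3S)-3-(tert-butyldimethylsilyloxy)-3-methylpent-4-enyl]cyclohex-2-en-1-yl}butan-2-one, via acid chloride 16 (not isolated)
Conditions: 1-chloro-N,N,2-trimethylprop-1-en-1-amine, CH2Cl2, 0 °C; then CH2N2 (excess), Et2O, 0 °C
Reagents that add atoms: diazomethane, C=[N+]=[N-]
Why: Neutral conversion into the acid chloride and acylation of diazomethane (first half of the Arndt–Eistert homologation) bring in C7 without touching the C8 stereocentre or the silyl ether.

Step 10
Reactants: 17 (3S)-1-diazo-3-{(1S)-1-[(3S)-3-(tert-butyldimethylsilyloxy)-3-methylpent-4-enyl]cyclohex-2-en-1-yl}butan-2-one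
Product: 19 N-methoxy-N-methyl-3-{1-[(3S)-3-(tert-butyldimethylsilyloxy)-3-methylpent-4-enyl]cyclohex-2-en-1-yl}butanamide (C8 and C9 configured as in 15), via ketene 18 (not isolated)
Conditions: PhCO2Ag (10 mol %), MeNH(OMe)·HCl, Et3N, THF, −20 → 23 °C, dark
Reagents that add atoms: N,O-dimethylhydroxylamine hydrochloride, CNOC.Cl
Why: Silver-catalysed Wolff rearrangement, in which C8 migrates with retention of configuration, gives a ketene that the hydroxylamine traps as the Weinreb amide, so the carbonyl carbon is now C6 and C7 is a methylene group.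

Step 11
Reactants: 19 N-methoxy-N-methyl-3-{1-[(3S)-3-(tert-butyldimethylsilyloxy)-3-methylpent-4-enyl]cyclohex-2-en-1-yl}butanamide
Product: 20 N-methoxy-N-methyl-3-{1-[(3S)-3-(tert-butyldimethylsilyloxy)-3-methylpent-4-enyl]-4-oxocyclohex-2-en-1-yl}butanamide (C2 ketone; C8 and C9 as in 15)
Conditions: Rh2(cap)4 (1 mol %; cap = caprolactamate), t-BuOOH (70% aq.), K2CO3, CH2Cl2, 23 °C
Reagents that add atoms: tert-butyl hydroperoxide, CC(C)(C)OO
Why: Allylic oxidation of the cyclohexene can take place only at C2, because the other allylic position C9 is quaternary and the vinyl group has no allylic hydrogen, which gives the 4,4-disubstituted cyclohexenone.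

Step 12
Reactants: 20 N-methoxy-N-methyl-3-{1-[(3S)-3-(tert-butyldimethylsilyloxy)-3-methylpent-4-enyl]-4-oxocyclohex-2-en-1-yl}butanamide
Product: 21 ring A 2-(tert-butyldimethylsilyloxy)cyclohexa-1,3-diene (C10=C1–C2(OTBS)=C3) carrying the Weinreb amide chain and the C11–C16 chain on C9
Conditions: TBSOTf, Et3N, CH2Cl2, −78 → 0 °C
Reagents that add atoms: tert-butyldimethylsilyl trifluoromethanesulfonate, CC(C)(C)[Si](C)(C)OS(=O)(=O)C(F)(F)F
Why: Soft enolisation (silyl enol ether formation) can remove a proton only from C3, since the gamma carbon C9 is quaternary, so the cross-conjugated 2-silyloxydiene forms as one regioisomer, and the Weinreb amide is not enolised under these conditions.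

Step 13
Reactants: 21 ring A 2-silyloxydiene Weinreb amide; 22 (E)-2-bromobut-2-ene
Product: 24 triene ketone: ring A 2-silyloxydiene with the chain C8H(Me17)–C7H2–C6(=O)–C5(Me19)=C4H(Me18) (E, tigloyl) on C9, via butenyllithium 23 (not isolated)
Conditions: 22, t-BuLi (2 equiv), Et2O, −78 °C; then 21, THF, −78 °C; pH 7 buffer; used at once
Reagents that add atoms: none
Why: Bromine–lithium exchange with retention of alkene geometry and addition of the alkenyllithium to the Weinreb amide (the chelated adduct releases the ketone only on work-up) unveil the tigloyl ketone after the diene is in place, so two enolisable enones never have to be told apart and the silyloxydiene doubles as protection of the ring enone.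

Step 14
Reactants: 24 triene ketone
Product: 25 Diels–Alder adduct: rings A, B and C closed, C1=C2 enol silane (2-OTBS), C6 ketone, 13-OTBS, configuration at C3, C4, C5, C8, C9 and C10 as in the target
Conditions: toluene (0.01 M), BHT (cat.), 130 °C, sealed tube
Reagents that add atoms: none
Why: Thermal, concerted but asynchronous [4+2] cycloaddition of normal electron demand between the 2-silyloxydiene C10=C1–C2(OTBS)=C3 of ring A and the (E)-enone C4=C5 that hangs from C9 through C8–C7–C6, the enol-ether carbon C3 bonding ahead to the beta carbon C4. The closest known reaction type is the intramolecular Diels–Alder reaction of cyclohexa-1,3-dienes that carry the dienophile on a three-atom chain at the sp3 ring carbon next to the diene, which gives bicyclo[2.2.2]octenes with a fused six-membered ring (tricyclo[5.3.1.0(3,8)]undecanes). Ring B (C5–C6–C7–C8–C9–C10) closes through the C5–C10 bond as the fused six-membered ring of the tether, and ring C closes through the C3–C4 bond in the bridged mode, which completes the bicyclo[2.2.2]octene. C10, C3 and C5 are dictated by C9, because the short tether lets the dienophile reach only the diene face that bears C8 and only with C6 turned toward the C9–C20 bridge, so Me19 points to the C1–C2 bridge; C4 follows from the E geometry of the alkene, which the suprafacial addition translates into Me18 cis to Me19. The step needs regioselectivity (C5 to C10, not to C3), secured by the tether length and by the matched polarity of C3 and C4, and chemoselectivity for the enone over the side-chain vinyl group C14=C15, which sits on a tether of the same length but is not activated; the moderate temperature that the activated pair allows should also stay below that of [1,5]-hydrogen shifts in the diene, which would scramble C9.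

Step 15
Reactants: 25 Diels–Alder adduct
Product: 26 C6 alcohol (equatorial on ring B, H6 on the face of Me17 and H10), C1=C2 enol silane and 13-OTBS retained
Conditions: Li, NH3(l), THF, EtOH, −78 °C; then NH4Cl
Reagents that add atoms: none
Why: Dissolving-metal reduction of the hindered C6 ketone is under thermodynamic control and should give the equatorial alcohol, since the axial epimer would suffer a 1,3-diaxial contact with Me17, while the enol silane masks the C2 carbonyl during this step.

Step 16
Reactants: 26 C6 alcohol
Product: 27 C6 acetate with C1=C2 enol silane and 13-OTBS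
Conditions: Ac2O, Et3N, DMAP (cat.), CH2Cl2, 23 °C
Reagents that add atoms: acetic anhydride, CC(=O)OC(C)=O
Why: DMAP-catalysed acetylation of the secondary alcohol, to which the enol silane and the tertiary silyl ether do not respond.

Step 17
Reactants: 27 C6 acetate with C1=C2 enol silane and 13-OTBS
Product: 29 target CNP0281208.1, via ketone silyl ether 28 (not isolated)
Conditions: HF·pyridine, pyridine, THF, 0 → 40 °C
Reagents that add atoms: none
Why: Fluoride-induced desilylation cleaves the enol silane first, which releases the C2 ketone (C1 is a methylene group, so no new stereocentre arises), and then the tertiary silyl ether at C13, while the acetate stays.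

Compound list
1 | (S)-(+)-linalool, (3S)-3,7-dimethylocta-1,6-dien-3-ol | C=C[C@@](C)(O)CCC=C(C)C | starting material
2 | tert-butyl{[(3S)-3,7-dimethylocta-1,6-dien-3-yl]oxy}dimethylsilane | C=C[C@@](C)(O[Si](C)(C)C(C)(C)C)CCC=C(C)C | intermediate
3 | ozonide of the 6,7-alkene of 2: 5-[(3S)-3-(tert-butyldimethylsilyloxy)-3-methylpent-4-enyl]-3,3-dimethyl-1,2,4-trioxolane | C=C[C@@](C)(O[Si](C)(C)C(C)(C)C)CCC1OOC(C)(C)O1 | intermediate
4 | (4S)-4-(tert-butyldimethylsilyloxy)-4-methylhex-5-enal | C=C[C@@](C)(O[Si](C)(C)C(C)(C)C)CCC=O | intermediate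
5 | (4S)-4-(tert-butyldimethylsilyloxy)-4-methylhex-5-enoic acid | C=C[C@@](C)(O[Si](C)(C)C(C)(C)C)CCC(=O)O | intermediate
6 | Barton ester: 2-thioxopyridin-1(2H)-yl (4S)-4-(tert-butyldimethylsilyloxy)-4-methylhex-5-enoate | C=C[C@@](C)(O[Si](C)(C)C(C)(C)C)CCC(=O)On1ccccc1=S | intermediate
7 | (3S)-3-(tert-butyldimethylsilyloxy)-5-iodo-3-methylpent-1-ene (C11–C16 fragment, iodine on C11) | C=C[C@@](C)(O[Si](C)(C)C(C)(C)C)CCI | intermediate
8 | 3-bromocyclohex-2-en-1-one | O=C1C=C(Br)CCC1 | starting material
9 | [(3S)-3-(tert-butyldimethylsilyloxy)-3-methylpent-4-enyl]zinc iodide | C=C[C@@](C)(O[Si](C)(C)C(C)(C)C)CC[Zn]I | intermediate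
10 | 3-[(3S)-3-(tert-butyldimethylsilyloxy)-3-methylpent-4-enyl]cyclohex-2-en-1-one | C=C[C@@](C)(O[Si](C)(C)C(C)(C)C)CCC1=CC(=O)CCC1 | intermediate
11 | (1S)-3-[(3S)-3-(tert-butyldimethylsilyloxy)-3-methylpent-4-enyl]cyclohex-2-en-1-ol | C=C[C@@](C)(O[Si](C)(C)C(C)(C)C)CCC1=C[C@@H](O)CCC1 | intermediate
12 | (1S)-3-[(3S)-3-(tert-butyldimethylsilyloxy)-3-methylpent-4-enyl]cyclohex-2-en-1-yl propanoate | C=C[C@@](C)(O[Si](C)(C)C(C)(C)C)CCC1=C[C@@H](OC(=O)CC)CCC1 | intermediate
13 | (E)-trimethylsilyl ketene acetal of 12 (methyl cis to the ring oxygen) | C=C[C@@](C)(O[Si](C)(C)C(C)(C)C)CCC1=C[C@@H](O/C(O[Si](C)(C)C)=C\C)CCC1 | intermediate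
14 | trimethylsilyl ester of 15 | C=C[C@@](C)(O[Si](C)(C)C(C)(C)C)CC[C@@]1(C=CCCC1)[C@H](C)C(=O)O[Si](C)(C)C | intermediate
15 | (2S)-2-{(1S)-1-[(3S)-3-(tert-butyldimethylsilyloxy)-3-methylpent-4-enyl]cyclohex-2-en-1-yl}propanoic acid (quaternary C9, C8 with Me17) | C=C[C@@](C)(O[Si](C)(C)C(C)(C)C)CC[C@@]1(C=CCCC1)[C@H](C)C(=O)O | intermediate
16 | acid chloride of 15 | C=C[C@@](C)(O[Si](C)(C)C(C)(C)C)CC[C@@]1(C=CCCC1)[C@H](C)C(=O)Cl | intermediate
17 | (3S)-1-diazo-3-{(1S)-1-[(3S)-3-(tert-butyldimethylsilyloxy)-3-methylpent-4-enyl]cyclohex-2-en-1-yl}butan-2-one | C=C[C@@](C)(O[Si](C)(C)C(C)(C)C)CC[C@@]1(C=CCCC1)[C@H](C)C(=O)C=[N+]=[N-] | intermediate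
18 | ketene from 17 (C8 bonded to the ketene CH, which is C7) | C=C[C@@](C)(O[Si](C)(C)C(C)(C)C)CC[C@@]1(C=CCCC1)[C@H](C)C=C=O | intermediate
19 | N-methoxy-N-methyl-3-{1-[(3S)-3-(tert-butyldimethylsilyloxy)-3-methylpent-4-enyl]cyclohex-2-en-1-yl}butanamide, C8 and C9 as in 15 | C=C[C@@](C)(O[Si](C)(C)C(C)(C)C)CC[C@@]1(C=CCCC1)[C@H](C)CC(=O)N(C)OC | intermediate
20 | N-methoxy-N-methyl-3-{1-[(3S)-3-(tert-butyldimethylsilyloxy)-3-methylpent-4-enyl]-4-oxocyclohex-2-en-1-yl}butanamide, C8 and C9 as in 15 | C=C[C@@](C)(O[Si](C)(C)C(C)(C)C)CC[C@@]1(C=CC(=O)CC1)[C@H](C)CC(=O)N(C)OC | intermediate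
21 | ring A 2-(tert-butyldimethylsilyloxy)cyclohexa-1,3-diene with Weinreb amide chain and C11–C16 chain on C9 | C=C[C@@](C)(O[Si](C)(C)C(C)(C)C)CC[C@@]1(C=CC(O[Si](C)(C)C(C)(C)C)=CC1)[C@H](C)CC(=O)N(C)OC | intermediate
22 | (E)-2-bromobut-2-ene | C/C=C(\C)Br | starting material
23 | (Z)-but-2-en-2-yllithium | C/C=C(\C)[Li] | intermediate
24 | triene ketone: ring A 2-silyloxydiene with (E)-2-methylbut-2-enoyl (tigloyl) ketone at C6 on the C8–C7 tether | C=C[C@@](C)(O[Si](C)(C)C(C)(C)C)CC[C@@]1(C=CC(O[Si](C)(C)C(C)(C)C)=CC1)[C@H](C)CC(=O)/C(C)=C/C | intermediate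
25 | Diels–Alder adduct: tricyclic core with C1=C2 enol silane (2-OTBS), C6 ketone, 13-OTBS | C=C[C@@](C)(O[Si](C)(C)C(C)(C)C)CC[C@@]12C[C@H]3C(O[Si](C)(C)C(C)(C)C)=C[C@@H]1[C@](C)([C@@H]3C)C(=O)C[C@H]2C | intermediate
26 | C6 equatorial alcohol of 25 | C=C[C@@](C)(O[Si](C)(C)C(C)(C)C)CC[C@@]12C[C@H]3C(O[Si](C)(C)C(C)(C)C)=C[C@@H]1[C@](C)([C@@H]3C)[C@H](O)C[C@H]2C | intermediate
27 | C6 acetate of 26 | C=C[C@@](C)(O[Si](C)(C)C(C)(C)C)CC[C@@]12C[C@H]3C(O[Si](C)(C)C(C)(C)C)=C[C@@H]1[C@](C)([C@@H]3C)[C@H](OC(C)=O)C[C@H]2C | intermediate
28 | 13-O-tert-butyldimethylsilyl ether of the target (C2 ketone free) | C=C[C@@](C)(O[Si](C)(C)C(C)(C)C)CC[C@@]12C[C@H]3C(=O)C[C@@H]1[C@](C)([C@@H]3C)[C@H](OC(C)=O)C[C@H]2C | intermediate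
29 | CNP0281208.1 | C=C[C@@](C)(O)CC[C@@]12C[C@H]3C(=O)C[C@@H]1[C@](C)([C@@H]3C)[C@H](OC(C)=O)C[C@H]2C | target

Total step count: 17. Longest linear sequence: 17 steps, from (S)-linalool; 3-bromocyclohex-2-en-1-one and (E)-2-bromobut-2-ene enter as bought materials.

Steps most likely to fail
1. Step 14 (key cycloaddition). The cycloaddition may be too slow, because the trisubstituted dienophile has to create the quaternary centre C5 next to C10; at the higher temperature this would need, addition of the side-chain vinyl group and hydrogen shifts in the diene begin to compete. The fallback sets out from 21. (E)-Prop-1-enyllithium F1, made from bought (E)-1-bromoprop-1-ene and t-BuLi, would be added to the Weinreb amide to give the (E)-propenyl ketone triene F2. Its less substituted dienophile should cyclise more readily under the same thermal conditions to the 19-nor adduct F3, which has hydrogen in place of Me19 on C5. C-Methylation of the more substituted, thermodynamic enolate of the C6 ketone (KOt-Bu, t-BuOH, THF, then MeI) would then place Me19 on the only face of C5 that the cage leaves open. The fallback comes back to the route at 25.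
2. Step 8 (Ireland–Claisen rearrangement). Chair and boat transition states may compete, which would erode the selectivity at C8, while C9 is safe through chirality transfer. The fallback sets out from 11. Johnson–Claisen rearrangement with triethyl orthoacetate (propanoic acid cat., 140 °C) would pass through the mixed ketene acetal F4 to the ethyl ester F5, which has C9 but no centre at C8 yet. Saponification would give the acid F6. Activation as the pivalic mixed anhydride F7 and coupling with (S)-4-benzyloxazolidin-2-one (Et3N, LiCl) would give the imide F8. Evans alkylation (NaN(SiMe3)2, MeI, −78 °C) would introduce Me17 under auxiliary control to give the methylated imide F9, and LiOH/H2O2 cleavage would come back to the route at 15.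
3. Step 15 (reduction at C6). Electron transfer may also attack the allylic silyl ether, or protonation may not be fully selective. The fallback sets out from 25. LiAlH4 (THF, −78 °C) would reduce the ketone under kinetic control, possibly mainly to the axial C6 epimer F10. Heating the mixture with Al(Oi-Pr)3 in i-PrOH–toluene with a trace of acetone (Meerwein–Ponndorf–Verley/Oppenauer equilibration through the ketone) would drain it into the equatorial alcohol, so the fallback comes back to the route at 26.

Further compounds
F1 | step 14 | (E)-prop-1-enyllithium | C/C=C/[Li]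
F2 | step 14 | (E)-propenyl ketone triene (24 without Me19) | C=C[C@@](C)(O[Si](C)(C)C(C)(C)C)CC[C@@]1(C=CC(O[Si](C)(C)C(C)(C)C)=CC1)[C@H](C)CC(=O)/C=C/C
F3 | step 14 | 19-nor adduct (25 with H on C5) | C=C[C@@](C)(O[Si](C)(C)C(C)(C)C)CC[C@@]12C[C@H]3C(O[Si](C)(C)C(C)(C)C)=C[C@@H]1[C@H]([C@@H]3C)C(=O)C[C@H]2C
F4 | step 8 | mixed ketene acetal of 11 (1-ethoxyvinyl ether) | C=C[C@@](C)(O[Si](C)(C)C(C)(C)C)CCC1=C[C@@H](OC(=C)OCC)CCC1
F5 | step 8 | ethyl 2-{1-[(3S)-3-(tert-butyldimethylsilyloxy)-3-methylpent-4-enyl]cyclohex-2-en-1-yl}acetate (C9 as in 15) | C=C[C@@](C)(O[Si](C)(C)C(C)(C)C)CC[C@@]1(C=CCCC1)CC(=O)OCC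
F6 | step 8 | acid of F5 | C=C[C@@](C)(O[Si](C)(C)C(C)(C)C)CC[C@@]1(C=CCCC1)CC(=O)O
F7 | step 8 | pivalic mixed anhydride of F6 | C=C[C@@](C)(O[Si](C)(C)C(C)(C)C)CC[C@@]1(C=CCCC1)CC(=O)OC(=O)C(C)(C)C
F8 | step 8 | imide of F6 with (S)-4-benzyloxazolidin-2-one | C=C[C@@](C)(O[Si](C)(C)C(C)(C)C)CC[C@@]1(C=CCCC1)CC(=O)N1[C@@H](Cc2ccccc2)COC1=O
F9 | step 8 | methylated imide (C8 with Me17 as in 15) | C=C[C@@](C)(O[Si](C)(C)C(C)(C)C)CC[C@@]1(C=CCCC1)[C@H](C)C(=O)N1[C@@H](Cc2ccccc2)COC1=O
F10 | step 15 | axial C6 epimer of 26 | C=C[C@@](C)(O[Si](C)(C)C(C)(C)C)CC[C@@]12C[C@H]3C(O[Si](C)(C)C(C)(C)C)=C[C@@H]1[C@](C)([C@@H]3C)[C@@H](O)C[C@H]2C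
A1 | direct plan | (5R)-2,5-dimethylcyclohex-2-en-1-one | C[C@@H]1CC=C(C)C(=O)C1
A2 | direct plan | (3S)-5-iodo-3-methyl-3-(triethylsilyloxy)pent-1-ene | C=C[C@@](C)(O[Si](CC)(CC)CC)CCI
A3 | direct plan | bicyclo[3.3.1]nonane with C10 methylene, C3 phenyl selenoester, 6-acetate and silylated side chain | C=C[C@@](C)(O[Si](CC)(CC)CC)CC[C@@]12C[C@@H](C(=O)[Se]c3ccccc3)[C@@H](C)[C@@](C)(C1=C)[C@H](OC(C)=O)C[C@H]2C
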